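**Plan**
1. Core numbering is N1, O2, C3, C3a, C4–C6, C6a (hexahydro-1H-cyclopenta[c]isoxazole). The enabling feature: the adjacent fusion carbons C3a and C6a of the cyclopentane ring carry, cis to each other, a C–C bond (to C3) and a C–N bond (to N1), and only O2 separates C3 from N1. With O2 deleted and C3 raised to a carbonyl, the isoxazolidine ring contracts to a cis-fused azetidin-2-one, the [2+2] adduct of symmetrical cyclopentene and an isocyanate.
2. Retrosynthetic cuts, in order: pyridine–CH2 of the C3 chain (B-alkyl Suzuki–Miyaura); C3–H (hemiketal reduction); C3–C1' (Grignard addition to the lactone); O2 taken out of N1–O2–C3 (back to the β-lactam N1–C3 bond); N1–CH2 of the C13 chain; then C3a–C3 and C6a–N1 together.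
3. Forward: the four-membered ring forms first on the preformed cyclopentene, as a temporary ring, and is N-alkylated. Its N1–C3 bond is then cleaved, O2 is put on N1, and relactonisation closes the five-membered N–O ring. The C3 chain and the second pyridine follow.
4. Stereochemistry: the cis C3a/C6a relation comes from the suprafacial cycloaddition, the absolute configuration from a lipase kinetic resolution of the lactam, and C3 from hydride delivery to the convex face of the bicyclic oxocarbenium ion (H3, H3a and H6a all cis).
5. Helpers and their removal: ClSO2 (activator, off in step 1), the N1–C3 bond (cleaved in step 5), the C3 carbonyl oxygen (leaves as the hemiketal OH in step 9).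

Key step: step 1

Remark: N1 inverts rapidly, so only C3, C3a and C6a are treated as stereocentres. Racemates 3 and 4 are drawn with relative configuration only.

**Step 1**
Reactants: 1 cyclopentene; 2 chlorosulfonyl isocyanate
Product: 4 (±)-cis-6-azabicyclo[3.2.0]heptan-7-one, via N-chlorosulfonyl lactam 3 (not isolated)
Conditions: CH2Cl2, 0 → 40 °C; then aq Na2SO3, NaHCO3, 0 °C
Reagents that add atoms: none
Why: Thermal [2+2] cycloaddition of an unactivated alkene with chlorosulfonyl isocyanate, the standard entry to N-unsubstituted β-lactams: the π bond of 1 attacks the isocyanate carbon, made strongly electrophilic by the ClSO2 group, in a concerted but asynchronous [π2s+π2a] process (at most a tight 1,4-dipole that collapses before any rotation), so that C3a–C3 and C6a–N1 are made in the same event. The one ring closed is the azetidin-2-one, and it closes by cycloaddition across the C=N bond of the heterocumulene onto the preformed cyclopentene, not by cyclisation of a chain. The two new stereocentres C3a and C6a are set relative to each other by suprafacial addition to the cis ring olefin, and a trans-fused bicyclo[3.2.0]heptanone is too strained to form, so only the cis lactam is expected, as a racemate. Regioselectivity is not needed because the two olefinic carbons of 1 are related by symmetry; what is needed is periselectivity for C=N over C=O and for ring closure over proton loss to the unsaturated N-sulfonyl amide, and the lack of any cation-stabilising substituent on 1 together with the non-polar medium favours closure. The ClSO2 activator is taken off in the same flask by sulfite reduction of the N-sulfonyl chloride at buffered pH, which leaves the strained amide intact.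

**Step 2**
Reactants: 4 (±)-cis-6-azabicyclo[3.2.0]heptan-7-one
Product: 5 (1S,5R)-6-azabicyclo[3.2.0]heptan-7-one
Conditions: CAL-B (immobilised), H2O (0.5 equiv), i-Pr2O, 60 °C, run slightly past half conversion; filter
Reagents that add atoms: none
Why: Lipase-catalysed enantioselective hydrolysis (kinetic resolution) of an alicyclic-fused β-lactam: the enzyme should open only the (1R,5S)-enantiomer to the insoluble cis-amino acid, so that the untouched (1S,5R)-lactam 5, which already has the C3a and C6a configuration of the target, is recovered from the filtrate.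

**Step 3**
Reactants: 6 3-methylpyridine; 7 1,12-dibromododecane
Product: 9 3-(13-bromotridecyl)pyridine, via 3-picolyllithium 8 (not isolated)
Conditions: LDA, THF, −78 °C; then 7 (3 equiv), −78 °C → rt
Reagents that add atoms: none
Why: Lateral lithiation of 3-picoline followed by SN2 alkylation; the excess of the symmetrical dibromide should hold back double alkylation, no stereocentre is involved, and 9 is used at once because it slowly quaternises itself.

**Step 4**
Reactants: 5 (1S,5R)-6-azabicyclo[3.2.0]heptan-7-one; 9 3-(13-bromotridecyl)pyridine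
Product: 11 (1S,5R)-6-[13-(pyridin-3-yl)tridecyl]-6-azabicyclo[3.2.0]heptan-7-one, via sodium lactamate 10 (not isolated)
Conditions: NaH, DMF, 0 °C; then 9, 0 °C → rt
Reagents that add atoms: none
Why: SN2 N-alkylation of a lactam anion, which is far more nucleophilic than the pyridine nitrogen and can be alkylated only once; the ring-fusion centres cannot epimerise because a trans-fused bicyclo[3.2.0]heptanone is out of reach.

**Step 5**
Reactants: 11 (1S,5R)-6-[13-(pyridin-3-yl)tridecyl]-6-azabicyclo[3.2.0]heptan-7-one
Product: 12 methyl (1S,2R)-2-{[13-(pyridin-3-yl)tridecyl]amino}cyclopentane-1-carboxylate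
Conditions: HCl (3 M in MeOH), reflux; then aq NaHCO3
Reagents that add atoms: methanol, CO
Why: Acid-promoted alcoholysis of a strained β-lactam (acyl–nitrogen cleavage) breaks the temporary N1–C3 bond; under acidic conditions the ester α-carbon C3a is not enolised, so the cis relation should be kept.

**Step 6**
Reactants: 12 methyl (1S,2R)-2-{[13-(pyridin-3-yl)tridecyl]amino}cyclopentane-1-carboxylate
Product: 13 methyl (1S,2R)-2-{(benzoyloxy)[13-(pyridin-3-yl)tridecyl]amino}cyclopentane-1-carboxylate
Conditions: (BzO)2, K2HPO4, DMF, rt
Reagents that add atoms: dibenzoyl peroxide, O=C(OOC(=O)c1ccccc1)c1ccccc1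
Why: Electrophilic N-oxygenation of a secondary amine by SN2 attack of nitrogen on the O–O bond of dibenzoyl peroxide puts O2 on N1 and stops at the protected hydroxylamine level; the aliphatic amine should react much faster than the pyridine and no carbon stereocentre is touched.

**Step 7**
Reactants: 13 methyl (1S,2R)-2-{(benzoyloxy)[13-(pyridin-3-yl)tridecyl]amino}cyclopentane-1-carboxylate
Product: 15 (3aS,6aR)-1-[13-(pyridin-3-yl)tridecyl]hexahydro-3H-cyclopenta[c]isoxazol-3-one, via N-hydroxy amino ester 14 (not isolated)
Conditions: K2CO3 (cat.), MeOH, 0 °C; then PPTS (cat.), toluene, 80 °C (−MeOH), Ar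
Reagents that add atoms: none
Why: Carbonate-catalysed transesterification removes the activated O-benzoyl group and the freed N–OH then lactonises onto the cis ester (5-exo-trig acyl substitution, driven by removal of methanol), which completes the insertion of O2 into the former N1–C3 bond; the weak base and low temperature should avoid epimerisation at C3a before the cis-locked bicycle forms.

**Step 8**
Reactants: 15 (3aS,6aR)-1-[13-(pyridin-3-yl)tridecyl]hexahydro-3H-cyclopenta[c]isoxazol-3-one; 16 8-bromooct-1-ene
Product: 18 (3aS,6aR)-3-(oct-7-en-1-yl)-1-[13-(pyridin-3-yl)tridecyl]hexahydro-1H-cyclopenta[c]isoxazol-3-ol (C3 epimers), via oct-7-enylmagnesium bromide 17 (not isolated)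
Conditions: 16, Mg, THF, rt; add to 15, THF, −78 °C; sat. aq NH4Cl at −78 °C
Reagents that add atoms: none
Why: Single addition of a Grignard reagent to a lactone carbonyl at low temperature, with a cold quench of the tetrahedral magnesium alkoxide, should stop at the cyclic hemiketal; the configuration at C3 is of no consequence because this carbon becomes planar in step 9, and the pyridine ring is inert to alkylmagnesium halides at −78 °C.

**Step 9**
Reactants: 18 (3aS,6aR)-3-(oct-7-en-1-yl)-1-[13-(pyridin-3-yl)tridecyl]hexahydro-1H-cyclopenta[c]isoxazol-3-ol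
Product: 20 (3S,3aS,6aR)-3-(oct-7-en-1-yl)-1-[13-(pyridin-3-yl)tridecyl]hexahydro-1H-cyclopenta[c]isoxazole, via bicyclic oxocarbenium ion 19 (not isolated)
Conditions: Et3SiH, BF3·OEt2 (excess, the basic nitrogens bind part of it), CH2Cl2, −78 → −20 °C; basic aqueous work-up
Reagents that add atoms: none
Why: Ionic reduction of a cyclic hemiketal (Lewis acid ionisation to the oxocarbenium ion 19, then hydride transfer from the silane): hydride should arrive on the convex face of the cis-bicyclo[3.3.0] cation, anti to the C3a–C4 bond and in line with inside attack on the envelope, which places H3 cis to H3a and H6a and the chain on the concave face, that is (3S); the terminal alkene and the N–O bond do not react with Et3SiH/BF3.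

**Step 10**
Reactants: 20 (3S,3aS,6aR)-3-(oct-7-en-1-yl)-1-[13-(pyridin-3-yl)tridecyl]hexahydro-1H-cyclopenta[c]isoxazole; 21 3-bromopyridine
Product: 23 pyrinodemin B, via B-alkyl-9-BBN 22 (not isolated)
Conditions: 9-BBN-H (excess), THF, rt; then 21, PdCl2(dppf) (cat.), aq NaOH, THF, 65 °C
Reagents that add atoms: none
Why: Anti-Markovnikov hydroboration of the terminal alkene followed by B-alkyl Suzuki–Miyaura coupling joins the last sp3–sp2 bond under conditions that leave the N–O bond and the three stereocentres alone; extra 9-BBN-H covers the amount bound by the two basic nitrogens.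

**Compound list**
1 | cyclopentene | C1=CCCC1 | starting material
2 | chlorosulfonyl isocyanate | O=C=NS(=O)(=O)Cl | starting material
3 | (±)-cis-6-(chlorosulfonyl)-6-azabicyclo[3.2.0]heptan-7-one (racemate, relative configuration drawn) | ClS(=O)(=O)N1C(=O)[C@H]2CCC[C@H]21 | intermediate
4 | (±)-cis-6-azabicyclo[3.2.0]heptan-7-one (racemate, relative configuration drawn) | N1C(=O)[C@H]2CCC[C@H]21 | intermediate
5 | (1S,5R)-6-azabicyclo[3.2.0]heptan-7-one | N1C(=O)[C@H]2CCC[C@H]21 | intermediate
6 | 3-methylpyridine | Cc1cccnc1 | starting material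
7 | 1,12-dibromododecane | BrCCCCCCCCCCCCBr | starting material
8 | 3-picolyllithium | [Li]Cc1cccnc1 | intermediate
9 | 3-(13-bromotridecyl)pyridine | BrCCCCCCCCCCCCCc1cccnc1 | intermediate
10 | sodium salt of (1S,5R)-6-azabicyclo[3.2.0]heptan-7-one | [Na+].[N-]1C(=O)[C@H]2CCC[C@H]21 | intermediate
11 | (1S,5R)-6-[13-(pyridin-3-yl)tridecyl]-6-azabicyclo[3.2.0]heptan-7-one | c1cncc(CCCCCCCCCCCCCN2C(=O)[C@H]3CCC[C@H]32)c1 | intermediate
12 | methyl (1S,2R)-2-{[13-(pyridin-3-yl)tridecyl]amino}cyclopentane-1-carboxylate | COC(=O)[C@H]1CCC[C@H]1NCCCCCCCCCCCCCc1cccnc1 | intermediate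
13 | methyl (1S,2R)-2-{(benzoyloxy)[13-(pyridin-3-yl)tridecyl]amino}cyclopentane-1-carboxylate | COC(=O)[C@H]1CCC[C@H]1N(OC(=O)c1ccccc1)CCCCCCCCCCCCCc1cccnc1 | intermediate
14 | methyl (1S,2R)-2-{hydroxy[13-(pyridin-3-yl)tridecyl]amino}cyclopentane-1-carboxylate | COC(=O)[C@H]1CCC[C@H]1N(O)CCCCCCCCCCCCCc1cccnc1 | intermediate
15 | (3aS,6aR)-1-[13-(pyridin-3-yl)tridecyl]hexahydro-3H-cyclopenta[c]isoxazol-3-one (cis-fused isoxazolidin-5-one, N1–O2–C3(=O)) | c1cncc(CCCCCCCCCCCCCN2OC(=O)[C@H]3CCC[C@H]32)c1 | intermediate
16 | 8-bromooct-1-ene | C=CCCCCCCBr | starting material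
17 | oct-7-enylmagnesium bromide | C=CCCCCCC[Mg]Br | intermediate
18 | (3aS,6aR)-3-(oct-7-en-1-yl)-1-[13-(pyridin-3-yl)tridecyl]hexahydro-1H-cyclopenta[c]isoxazol-3-ol (hemiketal, C3 epimers) | c1cncc(CCCCCCCCCCCCCN2OC(O)(CCCCCCC=C)[C@H]3CCC[C@H]32)c1 | intermediate
19 | (3aS,6aR)-bicyclic oxocarbenium ion, C3=O2(+) | c1cncc(CCCCCCCCCCCCCN2[O+]=C(CCCCCCC=C)[C@H]3CCC[C@H]32)c1 | intermediate
20 | (3S,3aS,6aR)-3-(oct-7-en-1-yl)-1-[13-(pyridin-3-yl)tridecyl]hexahydro-1H-cyclopenta[c]isoxazole | c1cncc(CCCCCCCCCCCCCN2O[C@@H](CCCCCCC=C)[C@H]3CCC[C@H]32)c1 | intermediate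
21 | 3-bromopyridine | Brc1cccnc1 | starting material
22 | 9-{8-[(3S,3aS,6aR)-1-[13-(pyridin-3-yl)tridecyl]hexahydro-1H-cyclopenta[c]isoxazol-3-yl]octyl}-9-borabicyclo[3.3.1]nonane | c1cncc(CCCCCCCCCCCCCN2O[C@@H](CCCCCCCCB4C5CCCC4CCC5)[C@H]3CCC[C@H]32)c1 | intermediate
23 | pyrinodemin B, (3S,3aS,6aR)-3-[8-(pyridin-3-yl)octyl]-1-[13-(pyridin-3-yl)tridecyl]hexahydro-1H-cyclopenta[c]isoxazole | c1cncc(CCCCCCCCCCCCCN2O[C@@H](CCCCCCCCc3cccnc3)[C@H]3CCC[C@H]32)c1 | target

**Total step count:** 10. **Longest linear sequence:** 9 (steps 1, 2, 4, 5, 6, 7, 8, 9, 10, from cyclopentene).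

**Steps most likely to fail**

Step 8. The tetrahedral magnesium alkoxide may collapse already at low temperature, because an aminoxide is a good leaving group, which would lead to a second addition. The Grignard reagent may also attack nitrogen with N–O cleavage, or simply enolise the lactone. The fallback sets out from 15. Aminolysis with MeNH(OMe)·HCl and i-PrMgCl opens the lactone to the N-hydroxy Weinreb amide F1. TBSCl and imidazole convert it into the O-silyl hydroxylamine F2. Reagent 17 then adds once through the chelated tetrahedral intermediate to give the ketone F3. Desilylation with fluoride frees the N–OH group, which closes onto the ketone, and the route is rejoined at 18.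

Step 9. Facial selectivity of hydride delivery may be poor. Ionisation of the electron-poor O–N-substituted hemiketal may also be slower than ring opening followed by retro-Michael loss of the hydroxylamine, or than epimerisation at C3a. The fallback sets out from 18. The open-chain keto tautomer is reduced under reagent control ((S)-Me-CBS, catecholborane, toluene, −78 °C, which spares the terminal alkene) to the (1R)-carbinol F4. A Mitsunobu-type cyclodehydration with cyanomethylenetributylphosphorane in hot toluene then forms O2–C3 by 5-exo-tet SN2 displacement with inversion. C3 is then set by the catalyst and by a stereospecific substitution instead of by the shape of the bicycle. The route is rejoined at 20.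

Step 6. The hindered secondary amine may attack the carbonyl carbon of the peroxide instead of oxygen (N-benzoylation), may react sluggishly, or the pyridine may compete for the peroxide. The fallback sets out from 12. Aza-Michael addition to acrylonitrile (MeOH, reflux) gives the tertiary amine F5. One equivalent of mCPBA (CH2Cl2, −78 → 0 °C) oxidises the more nucleophilic aliphatic nitrogen to the N-oxide F6. On warming, a Cope elimination through the acidified CH2 next to the nitrile leaves the free hydroxylamine. The route is rejoined at 14, which is lactonised as in the second stage of step 7.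

**Further compounds**
F1 | step 8 | (1S,2R)-2-{hydroxy[13-(pyridin-3-yl)tridecyl]amino}-N-methoxy-N-methylcyclopentane-1-carboxamide | CON(C)C(=O)[C@H]1CCC[C@H]1N(O)CCCCCCCCCCCCCc1cccnc1
F2 | step 8 | (1S,2R)-2-{(tert-butyldimethylsilyloxy)[13-(pyridin-3-yl)tridecyl]amino}-N-methoxy-N-methylcyclopentane-1-carboxamide | CON(C)C(=O)[C@H]1CCC[C@H]1N(O[Si](C)(C)C(C)(C)C)CCCCCCCCCCCCCc1cccnc1
F3 | step 8 | 1-[(1S,2R)-2-{(tert-butyldimethylsilyloxy)[13-(pyridin-3-yl)tridecyl]amino}cyclopentyl]non-8-en-1-one | C=CCCCCCCC(=O)[C@H]1CCC[C@H]1N(O[Si](C)(C)C(C)(C)C)CCCCCCCCCCCCCc1cccnc1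
F4 | step 9 | (1R)-1-[(1S,2R)-2-{hydroxy[13-(pyridin-3-yl)tridecyl]amino}cyclopentyl]non-8-en-1-ol | O[C@H](CCCCCCC=C)[C@H]1CCC[C@H]1N(O)CCCCCCCCCCCCCc1cccnc1
F5 | step 6 | methyl (1S,2R)-2-{(2-cyanoethyl)[13-(pyridin-3-yl)tridecyl]amino}cyclopentane-1-carboxylate | COC(=O)[C@H]1CCC[C@H]1N(CCC#N)CCCCCCCCCCCCCc1cccnc1
F6 | step 6 | N-oxide of methyl (1S,2R)-2-{(2-cyanoethyl)[13-(pyridin-3-yl)tridecyl]amino}cyclopentane-1-carboxylate | COC(=O)[C@H]1CCC[C@H]1[N+]([O-])(CCC#N)CCCCCCCCCCCCCc1cccnc1
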